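**Strategy.** Everything rests on opening the tetrasubstituted C1=C2 double bond of the 2,6,6-trimethylcyclohexene ring (C1 carries the side chain, C2 the methyl group) into two ketone carbonyls. A reductive carbonyl–carbonyl coupling with low-valent titanium then joins these two electrophilic carbons, closes the six-membered ring and installs the hindered olefin in one operation, late in the route. Its precursor is an open-chain 2,7-diketone that already carries the (E,E)-diene chain and the hydroquinone as its dimethyl ether. The quaternary CMe2 carbon (ring C6) flanking one carbonyl leaves the building-block ketone enolisable at one site only, so the chain is attached by a single enolate alkylation.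

Key step: step 7

Remark: the target has no stereocentre. Its only stereo-elements are the two E trisubstituted chain olefins, one bought with geranyl bromide and one set in step 2. Compounds 1, 2, 7 and 8 are taken as catalogue chemicals.

**Step 1**
Reactants: 1 1,4-dimethoxybenzene; 2 geranyl bromide, (2E)-1-bromo-3,7-dimethylocta-2,6-diene
Product: 4 2-[(2E)-3,7-dimethylocta-2,6-dien-1-yl]-1,4-dimethoxybenzene, via 2-lithio-1,4-dimethoxybenzene 3 (not isolated)
Conditions: n-BuLi, TMEDA, THF, 0 °C; then 2, −78 °C → rt
Reagents that add atoms: none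
Why: Directed ortho-lithiation of the dimethoxyarene followed by SN2 alkylation of the aryllithium at the primary allylic bromide; the E olefin of 2 is carried over unchanged.

**Step 2**
Reactants: 4 2-[(2E)-3,7-dimethylocta-2,6-dien-1-yl]-1,4-dimethoxybenzene
Product: 5 (2E,6E)-8-(2,5-dimethoxyphenyl)-2,6-dimethylocta-2,6-dien-1-ol
Conditions: SeO2 (0.3 equiv), t-BuOOH, salicylic acid (cat.), CH2Cl2, 0 °C → rt
Reagents that add atoms: tert-butyl hydroperoxide CC(C)(C)OO (terminal oxidant and oxygen source), relayed by selenium dioxide O=[Se]=O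
Why: Catalytic SeO2 allylic oxidation (ene reaction, then [2,3]-sigmatropic shift) should attack the terminal isopropylidene group at its (E)-methyl, which gives the E allylic alcohol by the inherent course of the mechanism; any enal from over-oxidation is removed by chromatography.

**Step 3**
Reactants: 5 (2E,6E)-8-(2,5-dimethoxyphenyl)-2,6-dimethylocta-2,6-dien-1-ol
Product: 6 2-[(2E,6E)-8-bromo-3,7-dimethylocta-2,6-dien-1-yl]-1,4-dimethoxybenzene
Conditions: CBr4, PPh3, CH2Cl2, 0 °C
Reagents that add atoms: carbon tetrabromide BrC(Br)(Br)Br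
Why: Appel bromination of a primary allylic alcohol under neutral conditions should proceed without allylic transposition or loss of olefin geometry; the bromide is used directly.

**Step 4**
Reactants: 7 isobutyronitrile; 8 2-(3-chloropropyl)-2-methyl-1,3-dioxolane
Product: 10 2,2-dimethyl-5-(2-methyl-1,3-dioxolan-2-yl)pentanenitrile, via lithiated isobutyronitrile 9 (not isolated)
Conditions: LiN(iPr)2 (LDA), THF, −78 °C; then 8, DMPU, −78 °C → rt
Reagents that add atoms: none
Why: Alkylation of a nitrile-stabilised tertiary carbanion by a primary chloride builds the quaternary carbon (ring C6 of the target); the dioxolane is inert to the base.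

**Step 5**
Reactants: 10 2,2-dimethyl-5-(2-methyl-1,3-dioxolan-2-yl)pentanenitrile
Product: 12 3,3-dimethyl-6-(2-methyl-1,3-dioxolan-2-yl)hexan-2-one, via N-lithio ketimine 11 (not isolated)
Conditions: MeLi, Et2O, 0 °C → rt; then aq. AcOH/NaOAc buffer (pH 5), THF, 0 °C → rt
Reagents that add atoms: methyllithium [Li]C; water O
Why: Addition of an organolithium to a nitrile without α-hydrogens stops at the ketimine salt, and buffered hydrolysis of the N–H ketimine at pH 5 should be much faster than cleavage of the dioxolane, giving the methyl ketone (ketone synthesis from a nitrile).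

**Step 6**
Reactants: 12 3,3-dimethyl-6-(2-methyl-1,3-dioxolan-2-yl)hexan-2-one; 6 2-[(2E,6E)-8-bromo-3,7-dimethylocta-2,6-dien-1-yl]-1,4-dimethoxybenzene
Product: 15 (10E,14E)-16-(2,5-dimethoxyphenyl)-6,6,10,14-tetramethylhexadeca-10,14-diene-2,7-dione, via lithium enolate 13 (not isolated), via ketal-protected alkylation product 14 (not isolated)
Conditions: LiN(iPr)2 (LDA), THF, −78 °C; then 6 (limiting), −78 → 0 °C; then 1 M aq. HCl, THF, rt
Reagents that add atoms: water O
Why: Ketone 12 can enolise only at its methyl group (quaternary carbon on the other side, second ketone masked), so the lithium enolate should undergo a single SN2 alkylation at the primary allylic bromide with retention of both E olefins, and the acidic work-up hydrolyses the dioxolane to release the second ketone.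

**Step 7**
Reactants: 15 (10E,14E)-16-(2,5-dimethoxyphenyl)-6,6,10,14-tetramethylhexadeca-10,14-diene-2,7-dione
Product: 16 2-[(2E,6E)-3,7-dimethyl-9-(2,6,6-trimethylcyclohex-1-en-1-yl)nona-2,6-dien-1-yl]-1,4-dimethoxybenzene
Conditions: TiCl3(DME)1.5, Zn–Cu couple, DME, reflux; 15 added by syringe pump at high dilution, then continued reflux
Reagents that add atoms: none
Why: Low-valent titanium generated from TiCl3(DME)1.5 and Zn–Cu transfers single electrons to both carbonyl groups, the two ketyl carbons (both electrophilic in 15) couple to a titanium-bound cis-pinacolate, and at reflux both oxygen atoms are given up to the titanium surface, leaving the tetrasubstituted C1=C2 olefin (intramolecular McMurry coupling). The closest known reaction is the McMurry cyclization of acyclic diketones to 1,2-dialkylcycloalkenes. The six-membered ring closes in a 6-exo-trig ketyl-to-carbonyl mode on the metal surface, helped by the gem-dimethyl group next to one carbonyl. No stereocentre is created and the new olefin is endocyclic, so its geometry is fixed by the ring. The step needs cyclization to beat intermolecular coupling, which slow addition at high dilution and the favourable six-membered closure should secure, and it needs the two E trisubstituted olefins and the aryl methyl ethers to stay untouched, which follows from the inertness of isolated alkenes and ethers to low-valent titanium. Since the substrate holds exactly two carbonyl groups and nothing else reducible, no regiochemical alternative exists.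

**Step 8**
Reactants: 16 2-[(2E,6E)-3,7-dimethyl-9-(2,6,6-trimethylcyclohex-1-en-1-yl)nona-2,6-dien-1-yl]-1,4-dimethoxybenzene
Product: 18 jaspaquinol, via benzoquinone 17 (not isolated)
Conditions: 16 added to (NH4)2Ce(NO3)6, MeCN/H2O, 0 °C; then Et2O extraction and shaking with aq. Na2S2O4 under Ar, rt
Reagents that add atoms: water O
Why: Oxidative demethylation by ceric ammonium nitrate should occur at the electron-rich dimethoxyarene, the most easily oxidised site, with water adding at the ipso carbons and methanol leaving to give the quinone, and dithionite reduction of the crude quinone returns the hydroquinone without touching the three olefins.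

**Compound list**
1 | 1,4-dimethoxybenzene | COc1ccc(OC)cc1 | starting material
2 | geranyl bromide, (2E)-1-bromo-3,7-dimethylocta-2,6-diene | CC(C)=CCC/C(C)=C/CBr | starting material
3 | 2-lithio-1,4-dimethoxybenzene | [Li]c1cc(OC)ccc1OC | intermediate
4 | 2-[(2E)-3,7-dimethylocta-2,6-dien-1-yl]-1,4-dimethoxybenzene | CC(C)=CCC/C(C)=C/Cc1cc(OC)ccc1OC | intermediate
5 | (2E,6E)-8-(2,5-dimethoxyphenyl)-2,6-dimethylocta-2,6-dien-1-ol | OC/C(C)=C/CC/C(C)=C/Cc1cc(OC)ccc1OC | intermediate
6 | 2-[(2E,6E)-8-bromo-3,7-dimethylocta-2,6-dien-1-yl]-1,4-dimethoxybenzene | BrC/C(C)=C/CC/C(C)=C/Cc1cc(OC)ccc1OC | intermediate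
7 | isobutyronitrile | CC(C)C#N | starting material
8 | 2-(3-chloropropyl)-2-methyl-1,3-dioxolane | CC1(CCCCl)OCCO1 | starting material
9 | lithiated isobutyronitrile (N-lithio ketenimine form) | CC(C)=C=N[Li] | intermediate
10 | 2,2-dimethyl-5-(2-methyl-1,3-dioxolan-2-yl)pentanenitrile | CC1(CCCC(C)(C)C#N)OCCO1 | intermediate
11 | N-lithio ketimine of 12 | CC1(CCCC(C)(C)C(C)=N[Li])OCCO1 | intermediate
12 | 3,3-dimethyl-6-(2-methyl-1,3-dioxolan-2-yl)hexan-2-one | CC(=O)C(C)(C)CCCC1(C)OCCO1 | intermediate
13 | lithium enolate of 12 | C=C(O[Li])C(C)(C)CCCC1(C)OCCO1 | intermediate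
14 | (8E,12E)-14-(2,5-dimethoxyphenyl)-4,4,8,12-tetramethyl-1-(2-methyl-1,3-dioxolan-2-yl)tetradeca-8,12-dien-5-one | CC1(CCCC(C)(C)C(=O)CC/C(C)=C/CC/C(C)=C/Cc2cc(OC)ccc2OC)OCCO1 | intermediate
15 | (10E,14E)-16-(2,5-dimethoxyphenyl)-6,6,10,14-tetramethylhexadeca-10,14-diene-2,7-dione | CC(=O)CCCC(C)(C)C(=O)CC/C(C)=C/CC/C(C)=C/Cc1cc(OC)ccc1OC | intermediate
16 | 2-[(2E,6E)-3,7-dimethyl-9-(2,6,6-trimethylcyclohex-1-en-1-yl)nona-2,6-dien-1-yl]-1,4-dimethoxybenzene | CC1=C(CC/C(C)=C/CC/C(C)=C/Cc2cc(OC)ccc2OC)C(C)(C)CCC1 | intermediate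
17 | 2-[(2E,6E)-3,7-dimethyl-9-(2,6,6-trimethylcyclohex-1-en-1-yl)nona-2,6-dien-1-yl]cyclohexa-2,5-diene-1,4-dione | CC1=C(CC/C(C)=C/CC/C(C)=C/CC2=CC(=O)C=CC2=O)C(C)(C)CCC1 | intermediate
18 | jaspaquinol, 2-[(2E,6E)-3,7-dimethyl-9-(2,6,6-trimethylcyclohex-1-en-1-yl)nona-2,6-dien-1-yl]benzene-1,4-diol | CC1=C(CC/C(C)=C/CC/C(C)=C/Cc2cc(O)ccc2O)C(C)(C)CCC1 | target

**Count.** Total: 8 steps. Longest linear sequence: 6 steps (1, 2, 3, 6, 7, 8); the ketone branch (steps 4, 5) joins at step 6.

**Steps most likely to fail**

Step 7. The coupling may stall at the pinacol stage because one carbonyl sits next to a quaternary carbon, or intermolecular coupling may compete with ring closure. The fallback sets out from 15 and comes back at 16, making the same bond in two known stages. SmI2 (divalent samarium) in THF/HMPA with t-BuOH at 0 °C → rt should effect ketyl–carbonyl pinacol cyclization to racemic cis-1-[(3E,7E)-9-(2,5-dimethoxyphenyl)-3,7-dimethylnona-3,7-dien-1-yl]-2,6,6-trimethylcyclohexane-1,2-diol F1, cis because both oxygens are held on samarium. Thiophosgene and DMAP in CH2Cl2 should convert it into the cis-fused cyclic thionocarbonate F2. Corey–Hopkins fragmentation with 1,3-dimethyl-2-phenyl-1,3,2-diazaphospholidine at 40 °C should then give 16 by syn elimination.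

Step 2. Site selectivity between the terminal and the internal trisubstituted olefin of 4 may be insufficient, and over-oxidation to the enal may erode material. The fallback sets out from 1 (through its lithio derivative 3) and comes back at 5, installing the oxygen before the arene. Commercial geranyl acetate F3, whose allylic acetate deactivates the internal olefin, is oxidised with SeO2/t-BuOOH to (2E,6E)-8-hydroxy-3,7-dimethylocta-2,6-dien-1-yl acetate F4. TBSCl/imidazole gives the silyl ether acetate F5, K2CO3/MeOH frees the allylic alcohol F6, and CBr4/PPh3 gives the allylic bromide F7. Coupling with aryllithium 3 under the conditions of step 1 gives the silyl ether F8, and Bu4NF in THF releases 5.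

Step 6. Proton transfer from the product to unreacted enolate may lead to double alkylation and incomplete conversion, and some SN2′ attack on the allylic bromide may occur. The fallback sets out from 12 and comes back at 14, using a soft, doubly stabilised enolate. NaH and dimethyl carbonate in refluxing THF should acylate the methyl group of 12 to give methyl 4,4-dimethyl-7-(2-methyl-1,3-dioxolan-2-yl)-3-oxoheptanoate F9. Its sodium enolate (NaH, THF, 0 °C → rt) should be alkylated once by 6 to give the α-alkylated β-keto ester F10, racemic at a centre that is lost in the next stage. Krapcho demethoxycarbonylation (LiCl, wet DMSO, 150 °C) gives 14, which is hydrolysed with 1 M aq. HCl as in step 6 to 15.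

**Further compounds**
F1 | step 7 | cis-1-[(3E,7E)-9-(2,5-dimethoxyphenyl)-3,7-dimethylnona-3,7-dien-1-yl]-2,6,6-trimethylcyclohexane-1,2-diol (racemic, one enantiomer drawn) | C[C@]1(O)CCCC(C)(C)[C@]1(O)CC/C(C)=C/CC/C(C)=C/Cc2cc(OC)ccc2OC
F2 | step 7 | cis-3a-[(3E,7E)-9-(2,5-dimethoxyphenyl)-3,7-dimethylnona-3,7-dien-1-yl]-4,4,7a-trimethylhexahydro-1,3-benzodioxole-2-thione (racemic, one enantiomer drawn) | C[C@]1(O3)CCCC(C)(C)[C@]1(OC3=S)CC/C(C)=C/CC/C(C)=C/Cc2cc(OC)ccc2OC
F3 | step 2 | geranyl acetate (purchased) | CC(C)=CCC/C(C)=C/COC(C)=O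
F4 | step 2 | (2E,6E)-8-hydroxy-3,7-dimethylocta-2,6-dien-1-yl acetate | OC/C(C)=C/CC/C(C)=C/COC(C)=O
F5 | step 2 | (2E,6E)-8-[(tert-butyldimethylsilyl)oxy]-3,7-dimethylocta-2,6-dien-1-yl acetate | CC(C)(C)[Si](C)(C)OC/C(C)=C/CC/C(C)=C/COC(C)=O
F6 | step 2 | (2E,6E)-8-[(tert-butyldimethylsilyl)oxy]-3,7-dimethylocta-2,6-dien-1-ol | CC(C)(C)[Si](C)(C)OC/C(C)=C/CC/C(C)=C/CO
F7 | step 2 | {[(2E,6E)-8-bromo-2,6-dimethylocta-2,6-dien-1-yl]oxy}(tert-butyl)dimethylsilane | CC(C)(C)[Si](C)(C)OC/C(C)=C/CC/C(C)=C/CBr
F8 | step 2 | tert-butyl{[(2E,6E)-8-(2,5-dimethoxyphenyl)-2,6-dimethylocta-2,6-dien-1-yl]oxy}dimethylsilane | CC(C)(C)[Si](C)(C)OC/C(C)=C/CC/C(C)=C/Cc1cc(OC)ccc1OC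
F9 | step 6 | methyl 4,4-dimethyl-7-(2-methyl-1,3-dioxolan-2-yl)-3-oxoheptanoate | COC(=O)CC(=O)C(C)(C)CCCC1(C)OCCO1
F10 | step 6 | methyl 2-[(2E,6E)-8-(2,5-dimethoxyphenyl)-2,6-dimethylocta-2,6-dien-1-yl]-4,4-dimethyl-7-(2-methyl-1,3-dioxolan-2-yl)-3-oxoheptanoate (racemic) | COC(=O)C(C/C(C)=C/CC/C(C)=C/Cc1cc(OC)ccc1OC)C(=O)C(C)(C)CCCC1(C)OCCO1
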